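**Retrosynthetic overview**
- Target ⇒ its 7,3'-di-O-benzyl ether. Ring B is bought as syringol. Rings A and C are made last and together.
- Rings A + C ⇒ one crossed [2+2+2] of an acyclic (S)-ynol-ether/alkyne 1,7-diyne with benzyl ethynyl ether (new bonds C4a–C8a, C8–C7, C6–C5).
- Diyne ⇒ (S)-2-arylpent-4-yn-1-ol (O-ethynylation with trichloroethene) ⇒ (S)-β-aryl-γ-butyrolactone (reduction, then C1 homologation). This lactone ring is only temporary.
- Lactone ⇒ rhodium/(S)-BINAP 1,4-addition of an aryl borate to furan-2(5H)-one, which sets the only stereocentre. The 1,1-dimethylallyl group comes from a γ-selective Suzuki coupling at the second bromide.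
- Aryl unit ⇒ symmetric 3,5-dibromide of O-benzylsyringol.

Assumption: the SMILES is read as the (3S)-isoflavan, and (S)-BINAP is taken to give the (S)-lactone, as it does with cyclopentenone and six-membered lactones.

**Step 1**
Reactants: 1 2,6-dimethoxyphenol (syringol)
Product: 2 2-(benzyloxy)-1,3-dimethoxybenzene
Conditions: BnBr, K2CO3, DMF, rt
Reagents that add atoms: benzyl bromide, BrCc1ccccc1
Why: Williamson etherification of the phenoxide; capping the OH removes its para-directing power so that only the two methoxy groups steer step 2, and the benzyl group survives every basic and organometallic step up to step 9.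

**Step 2**
Reactants: 2 2-(benzyloxy)-1,3-dimethoxybenzene
Product: 3 3-(benzyloxy)-1,5-dibromo-2,4-dimethoxybenzene
Conditions: NBS (2.1 equiv), MeCN, 0 °C → rt
Reagents that add atoms: N-bromosuccinimide, O=C1CCC(=O)N1Br
Why: Electrophilic aromatic bromination; the two equivalent positions ortho to one methoxy and para to the other are by far the most activated, while the position para to the twisted central benzyloxy group is meta to both methoxy groups, so a symmetric dibromide forms in which either bromine can be exchanged later.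

**Step 3**
Reactants: 3 3-(benzyloxy)-1,5-dibromo-2,4-dimethoxybenzene; 4 furan-2(5H)-one
Product: 7 (4S)-4-[3-(benzyloxy)-5-bromo-2,4-dimethoxyphenyl]oxolan-2-one, via aryllithium 5 (not isolated), via lithium aryltrimethoxyborate 6 (not isolated)
Conditions: n-BuLi (1.0 equiv per 3), Et2O, −78 °C; B(OMe)3, −78 °C → rt; then 4 (0.5 equiv), Rh(acac)(C2H4)2 (3 mol %), (S)-BINAP (3.3 mol %), H2O, dioxane, 100 °C, one pot
Reagents that add atoms: trimethyl borate, COB(OC)OC, and n-butyllithium, [Li]CCCC (their atoms sit only in 5 and 6; none stays in 7)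
Why: Bromine–lithium exchange with one equivalent of n-BuLi stops at the monolithio stage, the derived ate complex transmetalates to rhodium, and the Hayashi–Miyaura asymmetric 1,4-addition inserts the butenolide into the aryl–rhodium bond on the face left open by (S)-BINAP, which sets the only stereocentre as (S); the aryl bromide is inert to monovalent rhodium.

**Step 4**
Reactants: 7 (4S)-4-[3-(benzyloxy)-5-bromo-2,4-dimethoxyphenyl]oxolan-2-one; 8 4,4,5,5-tetramethyl-2-(3-methylbut-2-en-1-yl)-1,3,2-dioxaborolane (prenylboronic acid pinacol ester)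
Product: 9 (4S)-4-[3-(benzyloxy)-2,4-dimethoxy-5-(2-methylbut-3-en-2-yl)phenyl]oxolan-2-one
Conditions: Pd(OAc)2 (3 mol %), 1,1'-bis(di-tert-butylphosphino)ferrocene (4 mol %), K3PO4, THF/H2O 10:1, 60 °C; 1 M HCl work-up (re-closes any opened lactone)
Reagents that add atoms: none
Why: γ-Selective Suzuki–Miyaura allylation; the allylboronate transmetalates to aryl–palladium in the SE2' sense and the bulky wide-bite-angle diphosphine forces reductive elimination from the tertiary σ-allyl complex before it slips to the primary one, giving the 1,1-dimethylallyl group, while the non-acidic β-stereocentre stays (S).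

**Step 5**
Reactants: 9 (4S)-4-[3-(benzyloxy)-2,4-dimethoxy-5-(2-methylbut-3-en-2-yl)phenyl]oxolan-2-one; 10 dimethyl (1-diazo-2-oxopropyl)phosphonate (Ohira–Bestmann reagent)
Product: 12 (2S)-2-[3-(benzyloxy)-2,4-dimethoxy-5-(2-methylbut-3-en-2-yl)phenyl]pent-4-yn-1-ol, via lactol 11 (not isolated)
Conditions: i-Bu2AlH (1.15 equiv), CH2Cl2, −78 °C; MeOH quench; then 10 (1.5 equiv), K2CO3 (3 equiv), MeOH, 0 °C → rt, one pot
Reagents that add atoms: none
Why: Partial reduction stops at the aluminium lactolate at −78 °C, and the open hydroxy-aldehyde form of the lactol undergoes Ohira–Bestmann (Seyferth–Gilbert) homologation through an alkylidene carbene 1,2-hydrogen shift, turning the carbonyl carbon into C4a and adding C5; the stereocentre is β to the aldehyde and cannot epimerise.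

**Step 6**
Reactants: 12 (2S)-2-[3-(benzyloxy)-2,4-dimethoxy-5-(2-methylbut-3-en-2-yl)phenyl]pent-4-yn-1-ol; 13 trichloroethene
Product: 16 3-(benzyloxy)-1-[(2S)-1-(ethynyloxy)pent-4-yn-2-yl]-2,4-dimethoxy-5-(2-methylbut-3-en-2-yl)benzene, via dichlorovinyl ether 14 (not isolated), via dilithium bis-acetylide 15 (not isolated)
Conditions: KH (1.1 equiv), THF, 0 °C; 13 (1.1 equiv), −50 °C → rt; n-BuLi (3.3 equiv), −78 → −40 °C; MeOH, −78 °C; Et3N-deactivated SiO2
Reagents that add atoms: n-butyllithium, [Li]CCCC (lithium in 15 only)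
Why: Greene ynol ether synthesis; the alkoxide adds anti to dichloroacetylene formed in situ from 13, n-BuLi then causes loss of LiCl and chlorine–lithium exchange (the third equivalent only deprotonates the terminal alkyne) and methanol protonates both acetylides, with nothing touching the C–H stereocentre.

**Step 7**
Reactants: 17 benzyl alcohol; 13 trichloroethene
Product: 20 [(ethynyloxy)methyl]benzene (benzyl ethynyl ether), via benzyl dichlorovinyl ether 18 (not isolated), via lithium benzyloxyacetylide 19 (not isolated)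
Conditions: KH (1.1 equiv), THF, 0 °C; 13, −50 °C → rt; n-BuLi (2.2 equiv), −78 °C; MeOH, −78 °C; kept below 25 °C, used at once
Reagents that add atoms: n-butyllithium, [Li]CCCC (lithium in 19 only)
Why: The same Greene ynol ether sequence on benzyl alcohol; at or below room temperature the benzyl ethynyl ether does not yet undergo its [3,3] rearrangement, which needs about 60 °C.

**Step 8**
Reactants: 16 3-(benzyloxy)-1-[(2S)-1-(ethynyloxy)pent-4-yn-2-yl]-2,4-dimethoxy-5-(2-methylbut-3-en-2-yl)benzene; 20 benzyl ethynyl ether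
Product: 21 (3S)-7-(benzyloxy)-3-[3-(benzyloxy)-2,4-dimethoxy-5-(2-methylbut-3-en-2-yl)phenyl]-3,4-dihydro-2H-chromene
Conditions: [Rh(cod)2]BF4 (5 mol %), rac-BINAP (5 mol %), H2 pre-activation, CH2Cl2, rt; 16 added over 2 h to 20 (3 equiv)
Reagents that add atoms: none
Why: Proposed new method: crossed [2+2+2] alkyne cyclotrimerisation in which a cationic monovalent-rhodium/BINAP centre couples the ynol-ether and alkyl alkynes of 16 to a rhodacyclopentadiene (closing ring C through C4a–C8a) and then takes up 20 to close ring A; both ethynyl ethers are polarised (nucleophilic CH, electrophilic C–O carbon), so the electron-rich Rh–C8 carbon bonds to the oxygen-bearing carbon of 20 (head-to-tail, giving the 1,3-dioxygenated 7-benzyloxy arene and not the 6-isomer), and an initial intermolecular head-to-tail coupling of the two ynol ethers would lead to the same product because the tether only allows C4a to bond to C8a; the hindered vinyl group next to the quaternary carbon does not compete with alkynes, no stereocentre is made and C3 is untouched; closest known reaction type: cationic rhodium/BINAP-catalysed [2+2+2] cycloadditions of tethered diynes (ynamide- and aryl alkynyl ether-linked ones included) with terminal alkynes, and the head-to-tail cross-trimerisation of aryl ethynyl ethers.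

**Step 9**
Reactants: 21 (3S)-7-(benzyloxy)-3-[3-(benzyloxy)-2,4-dimethoxy-5-(2-methylbut-3-en-2-yl)phenyl]-3,4-dihydro-2H-chromene
Product: 22 (3S)-3-[3-hydroxy-2,4-dimethoxy-5-(2-methylbut-3-en-2-yl)phenyl]-3,4-dihydro-2H-chromen-7-ol (target)
Conditions: BCl3 (5 equiv), C6HMe5 (8 equiv), CH2Cl2, −78 °C, 45 min; CHCl3/MeOH quench
Reagents that add atoms: none
Why: Lewis acid debenzylation of aryl benzyl ethers with pentamethylbenzene as a non-basic benzyl cation trap; at −78 °C BCl3 cleaves only the benzylic C–O bonds and leaves the aryl methyl ethers, the chroman ether, the monosubstituted alkene and the stereocentre intact, whereas hydrogenolysis would saturate the vinyl group.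

**Compound list**
1 | 2,6-dimethoxyphenol | COc1cccc(OC)c1O | starting material
2 | 2-(benzyloxy)-1,3-dimethoxybenzene | COc1cccc(OC)c1OCc1ccccc1 | intermediate
3 | 3-(benzyloxy)-1,5-dibromo-2,4-dimethoxybenzene | COc1c(Br)cc(Br)c(OC)c1OCc1ccccc1 | intermediate
4 | furan-2(5H)-one | O=C1C=CCO1 | starting material
5 | [3-(benzyloxy)-5-bromo-2,4-dimethoxyphenyl]lithium | [Li]c1cc(Br)c(OC)c(OCc2ccccc2)c1OC | intermediate
6 | lithium [3-(benzyloxy)-5-bromo-2,4-dimethoxyphenyl]trimethoxyborate | [Li+].CO[B-](OC)(OC)c1cc(Br)c(OC)c(OCc2ccccc2)c1OC | intermediate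
7 | (4S)-4-[3-(benzyloxy)-5-bromo-2,4-dimethoxyphenyl]oxolan-2-one | Brc1cc([C@H]2COC(=O)C2)c(OC)c(OCc2ccccc2)c1OC | intermediate
8 | 4,4,5,5-tetramethyl-2-(3-methylbut-2-en-1-yl)-1,3,2-dioxaborolane | CC(C)=CCB1OC(C)(C)C(C)(C)O1 | starting material
9 | (4S)-4-[3-(benzyloxy)-2,4-dimethoxy-5-(2-methylbut-3-en-2-yl)phenyl]oxolan-2-one | C=CC(C)(C)c1cc([C@H]2COC(=O)C2)c(OC)c(OCc2ccccc2)c1OC | intermediate
10 | dimethyl (1-diazo-2-oxopropyl)phosphonate | COP(=O)(OC)C(=[N+]=[N-])C(C)=O | starting material
11 | (4S)-4-[3-(benzyloxy)-2,4-dimethoxy-5-(2-methylbut-3-en-2-yl)phenyl]oxolan-2-ol (anomer mixture) | C=CC(C)(C)c1cc([C@H]2COC(O)C2)c(OC)c(OCc2ccccc2)c1OC | intermediate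
12 | (2S)-2-[3-(benzyloxy)-2,4-dimethoxy-5-(2-methylbut-3-en-2-yl)phenyl]pent-4-yn-1-ol | C=CC(C)(C)c1cc([C@H](CC#C)CO)c(OC)c(OCc2ccccc2)c1OC | intermediate
13 | trichloroethene | ClC=C(Cl)Cl | starting material
14 | 3-(benzyloxy)-1-[(2S)-1-{[(E)-1,2-dichloroethenyl]oxy}pent-4-yn-2-yl]-2,4-dimethoxy-5-(2-methylbut-3-en-2-yl)benzene | C=CC(C)(C)c1cc([C@H](CC#C)CO/C(Cl)=C\Cl)c(OC)c(OCc2ccccc2)c1OC | intermediate
15 | dilithium bis-acetylide of 16 | C=CC(C)(C)c1cc([C@H](CC#C[Li])COC#C[Li])c(OC)c(OCc2ccccc2)c1OC | intermediate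
16 | 3-(benzyloxy)-1-[(2S)-1-(ethynyloxy)pent-4-yn-2-yl]-2,4-dimethoxy-5-(2-methylbut-3-en-2-yl)benzene | C=CC(C)(C)c1cc([C@H](CC#C)COC#C)c(OC)c(OCc2ccccc2)c1OC | intermediate
17 | benzyl alcohol | OCc1ccccc1 | starting material
18 | ({[(E)-1,2-dichloroethenyl]oxy}methyl)benzene | c1ccccc1CO/C(Cl)=C\Cl | intermediate
19 | lithium benzyloxyacetylide | [Li]C#COCc1ccccc1 | intermediate
20 | [(ethynyloxy)methyl]benzene | C#COCc1ccccc1 | intermediate
21 | (3S)-7-(benzyloxy)-3-[3-(benzyloxy)-2,4-dimethoxy-5-(2-methylbut-3-en-2-yl)phenyl]-3,4-dihydro-2H-chromene | C=CC(C)(C)c1cc([C@H]2COc3cc(OCc4ccccc4)ccc3C2)c(OC)c(OCc2ccccc2)c1OC | intermediate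
22 | (3S)-3-[3-hydroxy-2,4-dimethoxy-5-(2-methylbut-3-en-2-yl)phenyl]-3,4-dihydro-2H-chromen-7-ol | C=CC(C)(C)c1cc([C@H]2COc3cc(O)ccc3C2)c(OC)c(O)c1OC | target

**Totals:** 9 steps in all. The longest linear sequence is 8 steps (steps 1–6, 8, 9); step 7 is a one-step side branch.

**Three steps most likely to fail**

Step 8. The risks are formation of the 6-benzyloxy isomer, oligomerisation of 20, and slow closure of the 1,7-diyne.
The fallback keeps the joint closure of rings A and C but makes it regiospecific through an intramolecular inverse-demand Diels–Alder/retro-Diels–Alder reaction. It sets out from 12 and comes back at 21.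
- Commercial 3,5-dichloropyridazine and 17 (NaH, THF, 0 °C; the 5-chloride goes first) give 5-(benzyloxy)-3-chloropyridazine F1.
- The sodium alkoxide of 12 displaces the remaining chloride (NaH, DMF, 60 °C) to give the (S)-pyridazinyl pentynyl ether F2.
- Heating F2 in 1,3,5-triisopropylbenzene at 230 °C adds the tethered alkyne across C3 and C6 of the diazine and expels N2. This gives 21 directly, with the 7-oxygen fixed by its place on the diazine.

Step 4. The risks are the linear prenyl isomer and sluggish coupling next to the ortho-methoxy group.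
The fallback reverses the polarity and installs the group before the lactone. It sets out from 3 and comes back at 9.
- Prenol and picolinic acid (DCC, DMAP, CH2Cl2) give 3-methylbut-2-en-1-yl pyridine-2-carboxylate F3.
- One bromine of 3 is exchanged with i-PrMgCl·LiCl (THF, −15 °C) to give [3-(benzyloxy)-5-bromo-2,4-dimethoxyphenyl]magnesium chloride F4.
- With CuBr·SMe2, F4 displaces the magnesium-chelated picolinate of F3 in the SN2' sense and gives 3-(benzyloxy)-1-bromo-2,4-dimethoxy-5-(2-methylbut-3-en-2-yl)benzene F5.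
- F5 is taken through the one-pot sequence of step 3: n-BuLi to the aryllithium F6, B(OMe)3 to the lithium aryltrimethoxyborate F7, then 4, Rh(acac)(C2H4)2/(S)-BINAP and H2O. This delivers 9.

Step 3. The risks are protodeboronation of the electron-rich ortho-methoxy aryl and low turnover with the butenolide.
The fallback sets the stereocentre by hydride delivery instead of aryl delivery. It sets out from 3 (through borate 6, made as before) and comes back at 7.
- 6 is coupled with commercial 4-bromofuran-2(5H)-one (Pd(PPh3)4, THF/H2O, 50 °C). The vinylogous acyl bromide reacts far faster than the electron-rich aryl bromide. The product is 4-[3-(benzyloxy)-5-bromo-2,4-dimethoxyphenyl]furan-2(5H)-one F8.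
- Asymmetric copper hydride conjugate reduction then gives 7. Conditions: CuCl, NaOt-Bu, the p-tol-BINAP enantiomer that gives the (S)-product, polymethylhydrosiloxane, t-BuOH, toluene, 0 °C.

**Further compounds**
F1 | step 8 | 5-(benzyloxy)-3-chloropyridazine | Clc1cc(OCc2ccccc2)cnn1
F2 | step 8 | 5-(benzyloxy)-3-({(2S)-2-[3-(benzyloxy)-2,4-dimethoxy-5-(2-methylbut-3-en-2-yl)phenyl]pent-4-yn-1-yl}oxy)pyridazine | C=CC(C)(C)c1cc([C@H](CC#C)COc2cc(OCc3ccccc3)cnn2)c(OC)c(OCc2ccccc2)c1OC
F3 | step 4 | 3-methylbut-2-en-1-yl pyridine-2-carboxylate | CC(C)=CCOC(=O)c1ccccn1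
F4 | step 4 | [3-(benzyloxy)-5-bromo-2,4-dimethoxyphenyl]magnesium chloride | Cl[Mg]c1cc(Br)c(OC)c(OCc2ccccc2)c1OC
F5 | step 4 | 3-(benzyloxy)-1-bromo-2,4-dimethoxy-5-(2-methylbut-3-en-2-yl)benzene | C=CC(C)(C)c1cc(Br)c(OC)c(OCc2ccccc2)c1OC
F6 | step 4 | [3-(benzyloxy)-2,4-dimethoxy-5-(2-methylbut-3-en-2-yl)phenyl]lithium | C=CC(C)(C)c1cc([Li])c(OC)c(OCc2ccccc2)c1OC
F7 | step 4 | lithium [3-(benzyloxy)-2,4-dimethoxy-5-(2-methylbut-3-en-2-yl)phenyl]trimethoxyborate | [Li+].CO[B-](OC)(OC)c1cc(C(C)(C)C=C)c(OC)c(OCc2ccccc2)c1OC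
F8 | step 3 | 4-[3-(benzyloxy)-5-bromo-2,4-dimethoxyphenyl]furan-2(5H)-one | Brc1cc(C2=CC(=O)OC2)c(OC)c(OCc2ccccc2)c1OC
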